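Which flask holds the most target, counted against the starting material charged, is a question of accounts. So I keep a ledger for elm, the flask the forecast puts first, where the starting material is the limiting reagent, at 0.012 M against 0.150 M of partner and 0.0250 M of second substrate.

| flask | starting material | partner | second substrate | temperature | remark | time |
|---|---|---|---|---|---|---|
| grey | 0.015 M | 0.090 M | 0.050 M | 0 °C | run made earlier |  |
| green | 0.045 M | 0.090 M | 0.050 M | 40 °C | run made earlier |  |
| red | 0.12 M | 0.090 M | 0.050 M | 0 °C | run made earlier |  |
| violet | 0.050 M | 0.090 M | 0.033 M | 40 °C | run made earlier |  |
| elm | 0.012 M | 0.150 M | 0.0250 M | 35 °C |  | 20 min |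
| alder | 0.050 M | 0.0900 M | 0.0500 M | 35 °C |  | 20 min |
| ash | 0.015 M | 0.0900 M | 0.0120 M | 75 °C |  | 20 min |
| larch | 0.10 M | 0.400 M | 0.150 M | 35 °C |  | 20 min |
| cedar | 0.012 M | 0.0900 M | 0.0500 M | 15 °C |  | 20 min |
| maple | 0.15 M | 0.0900 M | 0.0120 M | 5 °C |  | 20 min |

| run | time / min | target / % |
|---|---|---|
| grey | 5.00 | 4 |
| grey | 15.0 | 11 |
| grey | 30.0 | 18 |
| grey | 50.0 | 26 |
| grey | 60.0 | 27 |
| green | 0.833 | 8 |
| green | 1.50 | 13 |
| green | 3.00 | 21 |
| green | 5.00 | 27 |
| green | 10.0 | 32 |
| red | 5.00 | 1 |
| red | 15.0 | 13 |
| red | 30.0 | 19 |
| red | 50.0 | 24 |
| red | 60.0 | 28 |
| violet | 0.833 | 6 |
| violet | 1.50 | 13 |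
| violet | 3.00 | 21 |
| violet | 5.00 | 26 |
| violet | 10.0 | 45 |

(each reading ± 2 percentage points)

1. ranking by amount of target, in percent of the starting material charged, from high to low, at 20 min (elm / alder / ash / larch / cedar / maple)
2. the same order at 1.0 min (elm / alder / ash / larch / cedar / maple)
3. the amount of target, in percent of the starting material charged of the flask you put first, at 20 min
4. the amount of target, in percent of the starting material charged of the flask you put last, at 20 min



The first entry comes from grey and red. Their charges of starting material differ by a factor of 8.00, yet their last readings are 27% and 28%, within the scatter of 2 percentage points, so in these two runs the charge does not move the target's share. The second entry comes from green and violet. Green has slowed at 32% by 10.0 min, while violet, with less second substrate, reads 45% at that time. I read this as a division: the starting material goes to target or to a rival route through second substrate, and the curve flattens as the starting material is shared out.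

So I carry one quantity, the selectivity factor: the odds of target against the rest of the charge at the last reading, divided by the ratio of partner to second substrate. Green gives odds of 0.471 at a ratio of 1.80, and violet gives 0.818 at 2.73. Their mean is 0.281, a reading that carries the scatter. Green still gains 5 points from 5.00 min to 10.0 min, so I take that rest to hold starting material not yet converted as well as rival product, and the factor then reads low, by an amount these runs do not give.

Elm is charged at a ratio of 6.00, so 62.7% of the converted starting material is booked to target. Elm runs 20 min, longer than green's last reading, though at 35 °C rather than 40 °C, and I book its charge as converted. These runs follow neither partner nor second substrate, so I cannot size the error of using the charged ratio in place of the moving one, and my reckoning for elm stands at 62.7%, with the factor read low.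

The forecast reads the curves differently, as “A + partner → target, then target + second substrate → product”. It gives elm > ash > alder > cedar > maple > larch at 20 min and ash > larch > elm > alder > cedar > maple at 1.0 min, with 46% on top (range 36% to 56%) and 5% last (range 2% to 14%). My figure for elm lies above the top of its range.

    second substrate + partner → second product (k = 1.20 M⁻¹ min⁻¹, Ea = 55.0 kJ mol⁻¹)
    partner → decomposed reagent (k = 0.0370 min⁻¹, Ea = 81.0 kJ mol⁻¹)
    starting material + partner → target (k = 1.10 M⁻¹ min⁻¹, Ea = 46.0 kJ mol⁻¹)
    starting material + second substrate → cross product (k = 3.20 M⁻¹ min⁻¹, Ea = 44.0 kJ mol⁻¹)
    (constants at 35 °C)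

The flasks give elm > larch > alder > ash > cedar > maple at 20 min and ash > larch > elm > alder > cedar > maple at 1.0 min, with elm at 69.3% and maple at 19.7%. The books of elm close with 22.2% cross product and 8.44% starting material beside the target. Elm's neighbour, charged with 0.10 M of second substrate, has a ratio of 1.50, so the factor 0.281 books 29.7% of its converted starting material to target. That neighbour holds 2.10% starting material, 34.6% target and 63.3% cross product.

All runs are simulated with constants of no real substance; noise was put on by code.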